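**Retrosynthetic overview**
1. Target 6 is the C2-symmetric malonate of two (5S,9S,10S)-labda-7,13E-dien-15-yl arms. All four rings and all six stereocentres are disconnected at once, back to the acyclic bis(geranylgeranyl) malonate 4.
2. Forward, one chiral-acid-promoted double polyene bicyclization closes both decalins in the same operation. In each arm ring A forms first (C4–C5 bond), then ring B (C9–C10 bond), and the cascade ends by loss of H-7.
3. The malonate serves as the stop group: chelated by SnCl4 it deactivates the 13,14-olefins. It also links the two arms, so a wrongly cyclized arm ends up mainly in the meso diastereomer, not in the enantiomer.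
4. 4 comes from geranylgeranyl hydrogen malonate 3 and geranylgeraniol 1; 3 comes from 1 and Meldrum's acid 2.

Assumption: (2E,6E,10E)-geranylgeraniol (annatto-derived) is taken as the commercial terpene input, and the (R)-configured chiral acid is assumed to give the (5S,9S,10S) arm; if the sense is opposite, the (S)-ligand is used with no other change.

Chiral acid (reagent, recovered): the 1:1 complex of SnCl4 with (R)-2'-(2-fluorobenzyloxy)-1,1'-binaphthalen-2-ol, a Lewis acid-assisted chiral Brønsted acid (LBA). The ligand is made from (R)-BINOL and 2-fluorobenzyl bromide.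

**Route**

Step 1
Reactants: 1 (2E,6E,10E)-geranylgeraniol; 2 Meldrum's acid (2,2-dimethyl-1,3-dioxane-4,6-dione)
Product: 3 (2E,6E,10E)-geranylgeranyl hydrogen malonate
Conditions: 2 (1.05 equiv), toluene, 85 °C, 4 h
Reagents that add atoms: none
Why: Alcoholysis of Meldrum's acid, in which the primary allylic alcohol opens the activated cyclic acylal and acetone is lost, gives the half-ester without coupling agent, acid chloride or base, so the four olefins keep their geometry and no stereocentre is formed.

Step 2
Reactants: 3 (2E,6E,10E)-geranylgeranyl hydrogen malonate; 1 (2E,6E,10E)-geranylgeraniol (second equivalent)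
Product: 4 bis[(2E,6E,10E)-geranylgeranyl] malonate
Conditions: dicyclohexylcarbodiimide (DCC, 1.1 equiv), 4-dimethylaminopyridine (DMAP, 10 mol%), CH2Cl2, 0 °C to rt, 3 h
Reagents that add atoms: none
Why: Steglich esterification, in which the carbodiimide activates the free carboxylic acid of 3 for acyl transfer to the primary allylic alcohol under neutral conditions at 0 °C, leaves the acid-sensitive polyene untouched and creates no stereocentre.

Step 3
Reactants: 4 bis[(2E,6E,10E)-geranylgeranyl] malonate
Product: 6 bis[(5S,9S,10S)-labda-7,13E-dien-15-yl] malonate, via half-cyclized mixed malonate 5 (not isolated)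
Conditions: SnCl4 (1.0 equiv), toluene, −78 °C, 15 min; then added to (R)-2'-(2-fluorobenzyloxy)-1,1'-binaphthalen-2-ol·SnCl4 (3.0 equiv), toluene, −78 °C, 48 h; aq NaHCO3 (ligand recovered; the proton is returned on elimination)
Reagents that add atoms: none
Why: Proposed new method: a double enantioselective proton-initiated polyene bicyclization (closest known reaction type: biomimetic cyclization of homofarnesol and polyprenyl arenes by BINOL-ether·SnCl4 chiral Brønsted acids) in which the chiral acid protonates one enantioface of each terminal isopropylidene, the all-E chain folds chair–chair so that anti addition across the 10,11- and 6,7-olefins of each arm fixes the 5α-H/10β-Me/9α-H trans-decalin, the C-8 cation loses the axial 7-H (E1) and hands the proton back to the stannate, the 13,14-olefin stays out because it is allylic to the SnCl4-chelated malonate, and since both arms are cyclized by the same chiral acid a mis-cyclized arm is diverted mainly into the meso diastereomer (Horeau-type amplification), so that 6 is formed in higher ee than a single cyclization would give.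

**Compound list**
1 | (2E,6E,10E)-geranylgeraniol | CC(C)=CCC/C(C)=C/CC/C(C)=C/CC/C(C)=C/CO | starting material
2 | Meldrum's acid (2,2-dimethyl-1,3-dioxane-4,6-dione) | CC1(C)OC(=O)CC(=O)O1 | starting material
3 | (2E,6E,10E)-geranylgeranyl hydrogen malonate | CC(C)=CCC/C(C)=C/CC/C(C)=C/CC/C(C)=C/COC(=O)CC(=O)O | intermediate
4 | bis[(2E,6E,10E)-geranylgeranyl] malonate | CC(C)=CCC/C(C)=C/CC/C(C)=C/CC/C(C)=C/COC(=O)CC(=O)OC/C=C(\C)CC/C=C(\C)CC/C=C(\C)CCC=C(C)C | intermediate
5 | (5S,9S,10S)-labda-7,13E-dien-15-yl (2E,6E,10E)-geranylgeranyl malonate (half-cyclized mixed malonate) | CC1=CC[C@H]2C(C)(C)CCC[C@]2(C)[C@H]1CC/C(C)=C/COC(=O)CC(=O)OC/C=C(\C)CC/C=C(\C)CC/C=C(\C)CCC=C(C)C | intermediate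
6 | bis[(5S,9S,10S)-labda-7,13E-dien-15-yl] malonate = bis{(2E)-3-methyl-5-[(1S,4aS,8aS)-2,5,5,8a-tetramethyl-1,4,4a,5,6,7,8,8a-octahydronaphthalen-1-yl]pent-2-en-1-yl} propanedioate | CC1=CC[C@H]2C(C)(C)CCC[C@]2(C)[C@H]1CC/C(C)=C/COC(=O)CC(=O)OC/C=C(\C)CC[C@H]1C(C)=CC[C@H]2C(C)(C)CCC[C@]12C | target

**Totals**
Total step count: 3. Longest linear sequence: 3 (1 → 3 → 4 → 6).

**Steps most likely to fail, with fallbacks**

Step 3 (by far the riskiest). Four things can go wrong:
- Olefin position: the C-8 cation can also lose a proton to the 8(17)- or 8-ene. Both arms must end as the 7-ene, so about 60% selectivity per arm leaves about 35% of the doubly correct product. It is isolated on AgNO3–silica.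
- Meso content: at an assumed 90:10 face selectivity per arm the statistical outcome is 81% of 6, 18% meso and 1% of the enantiomer. That gives 6 in about 98% ee, but the meso diastereomer must be removed by preparative HPLC on a chiral phase.
- Incomplete cyclization: the cascade may stop after ring A.
- Ionization: the SnCl4-chelated allylic malonate may ionize.

Fallback, setting out from 1 and returning at 6: cyclize the arm alone and join the arms last. 1 is acetylated (Ac2O, pyridine) to (2E,6E,10E)-geranylgeranyl acetate F1. F1 is bicyclized with the same chiral acid at −78 °C, with the acetate as stop group, to (5S,9S,10S)-labda-7,13E-dien-15-yl acetate F2, which is freed from its olefin isomers on AgNO3–silica. K2CO3 in MeOH gives (5S,9S,10S)-labda-7,13E-dien-15-ol F3, and its ee is raised above 99% by preparative chromatography on a chiral phase. Two equivalents of F3 are then coupled with malonic acid (DCC, DMAP, CH2Cl2) to give 6. No meso compound can form because each arm is enantiopure before the arms are joined.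

Step 2. The activated malonic half-acid can divert to N-acylurea or ketene-derived oligomers, which costs geranylgeraniol. Fallback, setting out from 3 and 1 and returning at 4: reverse the polarity of the ester bond formation and alkylate the carboxylate. 1 is converted with PBr3 (Et2O, −10 °C) into (2E,6E,10E)-geranylgeranyl bromide F4, and 3 is O-alkylated with F4 (Cs2CO3, DMF, rt) to give 4 with no activated acyl species involved.

Step 1. The half-ester can partly decarboxylate to the acetate if overheated, and traces of diester and malonic acid can form. Fallback, setting out from 1 and returning at 4, bypassing 3: build both ester bonds by transesterification. 1 and excess dimethyl malonate (Bu2SnO 5 mol%, toluene, 100 °C, MeOH distilled off) give (2E,6E,10E)-geranylgeranyl methyl malonate F5. After the excess dimethyl malonate is removed in vacuo, F5 and a second equivalent of 1 under the same catalyst give 4.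

**Further compounds**
F1 | step 3 | (2E,6E,10E)-geranylgeranyl acetate | CC(C)=CCC/C(C)=C/CC/C(C)=C/CC/C(C)=C/COC(C)=O
F2 | step 3 | (5S,9S,10S)-labda-7,13E-dien-15-yl acetate | CC1=CC[C@H]2C(C)(C)CCC[C@]2(C)[C@H]1CC/C(C)=C/COC(C)=O
F3 | step 3 | (5S,9S,10S)-labda-7,13E-dien-15-ol | CC1=CC[C@H]2C(C)(C)CCC[C@]2(C)[C@H]1CC/C(C)=C/CO
F4 | step 2 | (2E,6E,10E)-geranylgeranyl bromide | CC(C)=CCC/C(C)=C/CC/C(C)=C/CC/C(C)=C/CBr
F5 | step 1 | (2E,6E,10E)-geranylgeranyl methyl malonate | CC(C)=CCC/C(C)=C/CC/C(C)=C/CC/C(C)=C/COC(=O)CC(=O)OC
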